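Retrosynthesis: the two formyl groups and free phenols of ring A come off first (late bromination/formylation, thiolate demethylation) and the exocyclic methylene is traced to a ketone. The nine-membered ring is then cut inside the CH2–CH2 bridge between the methyl-bearing quaternary ether carbon C2 of the chroman and the cyclobutane CH next to the CMe2 carbon; that bridge is read as a hydrogenated cis C=C made from a 2-vinylchroman and a vinylcyclobutane.
The open-chain diene is cut once more at the C(=O)–CH2 bond (sulfone acylation) into a 2-methyl-2-vinylchroman with a 2-(phenylsulfonyl)ethyl arm at C3 and a trans-2-vinyl-3,3-dimethylcyclobutane ester.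
Forward: ring B as the 4-phenyldihydrocoumarin, then the C3 arm, then the C2 quaternary centre; the cyclobutane by Wolff ring contraction of a cyclopentanone, which puts the vinyl group next to the gem-dimethyl carbon without ambiguity; ketone union; nine-membered ring by metathesis; hydrogenation, methylenation, diformylation, demethylation.
Stereochemistry: C4 from a rhodium/(R)-SEGPHOS phenyl addition, C3 by enolate addition anti to phenyl, C2 by axial capture of an oxocarbenium ion anti to the C3 arm; the vinyl-bearing cyclobutane carbon from a rhodium/(S)-BINAP vinyl addition, its neighbour by equilibration to the trans ester.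

Key step: step 11

Remark: the facial sense of the two rhodium-catalysed additions is assigned by analogy with unsubstituted coumarins and cyclopentenone (the enantiomeric ligand is used if a substrate responds in the opposite sense); phenyl vinyl sulfone, the two potassium organotrifluoroborates and 4,4-dimethylcyclopent-2-en-1-one are taken to be purchasable.

Step 1
Reactants: 1 5,7-dimethoxycoumarin; 2 phenylboronic acid
Product: 3 (4R)-5,7-dimethoxy-4-phenylchroman-2-one
Conditions: Rh(acac)(C2H4)2 (3 mol%), (R)-SEGPHOS (3.3 mol%), 2 (5 equiv), dioxane/H2O 10:1, 60 °C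
Reagents that add atoms: none
Why: Rhodium-catalysed asymmetric conjugate addition of arylboronic acids to coumarins (Hayashi–Miyaura reaction) is established, and the phenylrhodium species bound to (R)-SEGPHOS should add to the enone face that makes C4 (R), as it does for simple coumarins.

Step 2
Reactants: 3 (4R)-5,7-dimethoxy-4-phenylchroman-2-one; 4 phenyl vinyl sulfone
Product: 5 (3S,4R)-5,7-dimethoxy-4-phenyl-3-[2-(phenylsulfonyl)ethyl]chroman-2-one (3,4-trans)
Conditions: LiN(SiMe3)2 (1.05 equiv), THF, −78 °C; 4 (1.2 equiv), −78 → −40 °C; AcOH quench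
Reagents that add atoms: none
Why: Michael addition of the lactone lithium enolate to the vinyl sulfone should take place on the face opposite the pseudo-axial 4-phenyl group, as alkylations of 4-aryl-3,4-dihydrocoumarin enolates do, which sets C3 trans to phenyl and installs a two-carbon arm ending in a carbanion-stabilising sulfone.

Step 3
Reactants: 5 (3S,4R)-5,7-dimethoxy-4-phenyl-3-[2-(phenylsulfonyl)ethyl]chroman-2-one
Product: 7 (3S,4R)-2,5,7-trimethoxy-2-methyl-4-phenyl-3-[2-(phenylsulfonyl)ethyl]chroman as a mixture of C2 epimers, via 2-methylidenechroman enol ether 6 (not isolated)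
Conditions: Cp2TiMe2 (2.5 equiv), toluene, 65 °C, dark; filtration through basic Al2O3; then MeOH, pyridinium p-toluenesulfonate (5 mol%), 0 °C
Reagents that add atoms: dimethyltitanocene Cp2TiMe2, C[Ti](C)(C1C=CC=C1)C1C=CC=C1; methanol, CO
Why: Petasis methylenation turns lactones into exocyclic enol ethers without enolising C3, and acid-catalysed Markovnikov addition of methanol then gives the mixed O-aryl O-methyl ketal, whose C2 configuration is irrelevant because that carbon is ionised in the next step.

Step 4
Reactants: 7 (3S,4R)-2,5,7-trimethoxy-2-methyl-4-phenyl-3-[2-(phenylsulfonyl)ethyl]chroman; 8 potassium trifluoro[(trimethylsilyl)ethynyl]borate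
Product: 10 (2S,3S,4R)-2-ethynyl-5,7-dimethoxy-2-methyl-4-phenyl-3-[2-(phenylsulfonyl)ethyl]chroman, via silylalkyne 9 (not isolated)
Conditions: 8 (2 equiv), BF3·OEt2 (2 equiv), MeCN/CH2Cl2, −40 → 0 °C; aqueous NaHCO3 work-up; then K2CO3 (0.2 equiv), MeOH, 23 °C
Reagents that add atoms: none
Why: Lewis-acid ionisation of the ketal gives a 2-methylchromanylium (oxocarbenium) ion that is captured by the alkynylboron nucleophile (acetal substitution by an organotrifluoroborate), and the slim linear alkyne should enter axially on the face anti to the pseudo-axial C3 arm, placing the alkyne trans and the methyl cis to that arm, before methanolysis removes the silyl group.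

Step 5
Reactants: 10 (2S,3S,4R)-2-ethynyl-5,7-dimethoxy-2-methyl-4-phenyl-3-[2-(phenylsulfonyl)ethyl]chroman
Product: 11 (2R,3S,4R)-2-ethenyl-5,7-dimethoxy-2-methyl-4-phenyl-3-[2-(phenylsulfonyl)ethyl]chroman
Conditions: H2 (1 atm), Pd/CaCO3–Pb(OAc)2 (5% Pd), quinoline, EtOAc, 23 °C
Reagents that add atoms: none
Why: Lindlar semihydrogenation of a terminal alkyne stops at the alkene and touches neither the sulfone nor the aryl ethers, so the 2-methyl-2-vinylchroman is obtained with C2 unchanged in space.

Step 6
Reactants: 12 4,4-dimethylcyclopent-2-en-1-one; 13 potassium trifluoro(vinyl)borate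
Product: 14 (3S)-3-ethenyl-4,4-dimethylcyclopentan-1-one
Conditions: [Rh(cod)2]BF4 (3 mol%), (S)-BINAP (3.3 mol%), 13 (2 equiv), toluene/H2O 4:1, 100 °C
Reagents that add atoms: none
Why: Rhodium-catalysed asymmetric 1,4-addition of an alkenylboron reagent to a cyclic enone, in which the (S)-BINAP complex should deliver vinyl to the face that gives the (S) centre, the carbon that later becomes the vinyl-bearing cyclobutane carbon next to CMe2.

Step 7
Reactants: 14 (3S)-3-ethenyl-4,4-dimethylcyclopentan-1-one
Product: 16 (3S)-2-diazo-3-ethenyl-4,4-dimethylcyclopentan-1-one, via trifluoroacetyl ketone 15 (not isolated)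
Conditions: LiN(SiMe3)2 (1.1 equiv), THF, −78 °C; CF3CO2CH2CF3 (1.2 equiv); aqueous HCl work-up; then MeSO2N3 (1.5 equiv), Et3N (1.5 equiv), H2O (1 equiv), MeCN, 23 °C
Reagents that add atoms: 2,2,2-trifluoroethyl trifluoroacetate, O=C(OCC(F)(F)F)C(F)(F)F; methanesulfonyl azide, CS(=O)(=O)N=[N+]=[N-]
Why: Detrifluoroacetylative diazo transfer (a Regitz-type diazo transfer on an activated ketone) should be regioselective because kinetic deprotonation prefers C2, whose hydrogen trans to the vinyl group is unencumbered, over C5 beside the quaternary carbon, so the diazo group ends up between the carbonyl and the vinyl-bearing carbon.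

Step 8
Reactants: 16 (3S)-2-diazo-3-ethenyl-4,4-dimethylcyclopentan-1-one
Product: 19 methyl (1S,2R)-2-ethenyl-3,3-dimethylcyclobutane-1-carboxylate (trans), via ketene 17 (not isolated), via cis ester 18 (not isolated)
Conditions: hν (365 nm), MeOH, 0–20 °C; then NaOMe (0.3 equiv), MeOH, 50 °C
Reagents that add atoms: methanol, CO
Why: Photochemical Wolff rearrangement of the cyclic α-diazo ketone contracts the ring by migration of C5 to the carbene carbon, methanol traps the ketene as the ester, and methoxide equilibration at the only enolisable stereocentre should settle on the trans isomer while the vinyl-bearing centre from step 6 is untouched.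

Step 9
Reactants: 11 (2R,3S,4R)-2-ethenyl-5,7-dimethoxy-2-methyl-4-phenyl-3-[2-(phenylsulfonyl)ethyl]chroman; 19 methyl (1S,2R)-2-ethenyl-3,3-dimethylcyclobutane-1-carboxylate
Product: 20 1-[(1S,2R)-2-ethenyl-3,3-dimethylcyclobutyl]-3-[(2R,3S,4R)-2-ethenyl-5,7-dimethoxy-2-methyl-4-phenylchroman-3-yl]-2-(phenylsulfonyl)propan-1-one (both epimers at the sulfonyl carbon)
Conditions: 11, n-BuLi (2.1 equiv), THF, −78 → −30 °C; then 19 (1.3 equiv), −78 → 0 °C; aqueous NH4Cl
Reagents that add atoms: none
Why: Acylation of a lithiated sulfone by an ester (β-keto sulfone synthesis) joins the fragments at the future ketone carbon, two equivalents of base being used because the product is more acidic than the starting sulfone, and the cyclobutane ester is slow to enolise.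

Step 10
Reactants: 20 β-keto sulfone from step 9
Product: 21 1-[(1S,2R)-2-ethenyl-3,3-dimethylcyclobutyl]-3-[(2R,3S,4R)-2-ethenyl-5,7-dimethoxy-2-methyl-4-phenylchroman-3-yl]propan-1-one
Conditions: SmI2 (2.5 equiv), THF/MeOH, −78 °C
Reagents that add atoms: none
Why: Reductive desulfonylation of β-keto sulfones by SmI2 is fast at −78 °C and passes through the samarium enolate on the methylene side only, so the ketone is released without epimerising the cyclobutane or touching the two vinyl groups.

Step 11
Reactants: 21 diene ketone from step 10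
Product: 22 (Z)-cyclononenone tetracycle in which chroman C2 and C3 and cyclobutane C1 and C2 lie in a nine-membered ring: C3–CH2–CH2–C(=O)–cyclobutane C1, cyclobutane C2–CH=CH–C2 (all five stereocentres as in 21)
Conditions: RuCl2(=CHPh)(PCy3)(H2IMes) (second-generation Grubbs catalyst, 10 mol% in two portions), toluene (1 mM), 80 °C, argon sparge
Reagents that add atoms: none
Why: The step is an olefin metathesis by the metallacyclobutane mechanism: the ruthenium benzylidene exchanges with one terminal vinyl group, the new alkylidene undergoes [2+2] cycloaddition with the second vinyl group, and cycloreversion releases ethylene and the ring alkene. The closest known reaction type is ring-closing metathesis to medium-sized carbocycles with second-generation ruthenium catalysts, including closures through a vinylcyclobutane next to a gem-dimethyl carbon. One ring is closed, the nine-membered carbocycle, by joining the two vinyl CH carbons end to end so that the new C=C lies inside the ring. No stereocentre is created; the ring size allows only the Z alkene, and that geometry disappears on hydrogenation. The step needs ring closure to win over intermolecular metathesis, which high dilution, removal of ethylene, the trans arrangement of the two chains on the rigid chroman, the trans-1,2-disubstituted cyclobutane and the sp2 ketone carbon should secure. The ketone is inert to the catalyst and keeps the future methylene position free of a 1,1-disubstituted alkene that would otherwise close a six-membered ring with the chroman vinyl group.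

Step 12
Reactants: 22 (Z)-cyclononenone tetracycle
Product: 23 saturated tetracyclic ketone (22 with the ring C=C reduced to CH2–CH2)
Conditions: H2 (1 atm), Pt/C (5%), EtOAc, 23 °C
Reagents that add atoms: none
Why: Heterogeneous catalytic hydrogenation over platinum saturates the strained cis-disubstituted ring alkene, platinum has far less tendency than palladium to cleave the allylic C2–O bond, and the ketone and arenes are inert at 1 atm.

Step 13
Reactants: 23 saturated tetracyclic ketone
Product: 24 exocyclic methylene compound (the 5,7-di-O-methyl ether of the target without its two formyl groups)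
Conditions: Ph3PCH3Br (4 equiv), KOt-Bu (3.8 equiv), toluene, 23 → 80 °C
Reagents that add atoms: methyltriphenylphosphonium bromide, C[P+](c1ccccc1)(c1ccccc1)c1ccccc1.[Br-]
Why: Wittig methylenation of a cyclobutyl ketone inside a bicyclo[7.2.0]undecane is the classical way to the caryophyllene-type exocyclic methylene, and the trans ring fusion at the enolisable cyclobutane carbon is the thermodynamically preferred one under the basic conditions.

Step 14
Reactants: 24 exocyclic methylene compound
Product: 25 6,8-dibromide of 24 (both free positions of ring A brominated)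
Conditions: N-bromosuccinimide (2.1 equiv), MeCN/CH2Cl2, −20 → 0 °C, dark
Reagents that add atoms: N-bromosuccinimide, O=C1CCC(=O)N1Br
Why: Electrophilic aromatic bromination by N-bromosuccinimide is very fast at the two remaining ring A positions, each flanked by two oxygen substituents, and in dry aprotic solvent at low temperature should outpace any reaction at the 1,1-disubstituted alkene.

Step 15
Reactants: 25 6,8-dibromide
Product: 26 6,8-dicarbaldehyde (5,7-di-O-methyl ether of the target)
Conditions: t-BuLi (4.4 equiv), THF/Et2O, −78 °C; then DMF (excess), −78 → 0 °C; aqueous NH4Cl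
Reagents that add atoms: N,N-dimethylformamide, CN(C)C=O
Why: Twofold bromine–lithium exchange followed by formylation with DMF (Bouveault aldehyde synthesis) introduces both aldehydes under non-acidic conditions that the methylene group next to the cyclobutane tolerates, which strongly Lewis-acidic electrophilic formylation would not guarantee.

Step 16
Reactants: 26 6,8-dicarbaldehyde dimethyl ether
Product: 27 target CNP0253700.4
Conditions: NaSEt (8 equiv), DMF, 110 °C; 1 M HCl work-up at 0 °C
Reagents that add atoms: none
Why: Nucleophilic demethylation by thiolate (SN2 at the methyl carbon) is accelerated for methoxy groups ortho or para to formyl groups because the phenoxide leaving group is stabilised, and the basic conditions leave the exocyclic alkene, the cyclobutane and the tertiary C2–O bond untouched.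

Compound list
1 | 5,7-dimethoxycoumarin | COc1cc(OC)c2ccc(=O)oc2c1 | starting material
2 | phenylboronic acid | OB(O)c1ccccc1 | starting material
3 | (4R)-5,7-dimethoxy-4-phenylchroman-2-one | O=C1C[C@H](c2ccccc2)c2c(OC)cc(OC)cc2O1 | intermediate
4 | phenyl vinyl sulfone | C=CS(=O)(=O)c1ccccc1 | starting material
5 | (3S,4R)-5,7-dimethoxy-4-phenyl-3-[2-(phenylsulfonyl)ethyl]chroman-2-one | O=C1[C@@H](CCS(=O)(=O)c2ccccc2)[C@H](c2ccccc2)c2c(OC)cc(OC)cc2O1 | intermediate
6 | (3S,4R)-5,7-dimethoxy-2-methylidene-4-phenyl-3-[2-(phenylsulfonyl)ethyl]chroman (enol ether) | C=C1[C@@H](CCS(=O)(=O)c2ccccc2)[C@H](c2ccccc2)c2c(OC)cc(OC)cc2O1 | intermediate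
7 | (3S,4R)-2,5,7-trimethoxy-2-methyl-4-phenyl-3-[2-(phenylsulfonyl)ethyl]chroman (both C2 epimers) | COC1(C)[C@@H](CCS(=O)(=O)c2ccccc2)[C@H](c2ccccc2)c2c(OC)cc(OC)cc2O1 | intermediate
8 | potassium trifluoro[(trimethylsilyl)ethynyl]borate | C[Si](C)(C)C#C[B-](F)(F)F.[K+] | starting material
9 | (2S,3S,4R)-5,7-dimethoxy-2-methyl-4-phenyl-3-[2-(phenylsulfonyl)ethyl]-2-[(trimethylsilyl)ethynyl]chroman | C[Si](C)(C)C#C[C@]1(C)[C@@H](CCS(=O)(=O)c2ccccc2)[C@H](c2ccccc2)c2c(OC)cc(OC)cc2O1 | intermediate
10 | (2S,3S,4R)-2-ethynyl-5,7-dimethoxy-2-methyl-4-phenyl-3-[2-(phenylsulfonyl)ethyl]chroman | C#C[C@]1(C)[C@@H](CCS(=O)(=O)c2ccccc2)[C@H](c2ccccc2)c2c(OC)cc(OC)cc2O1 | intermediate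
11 | (2R,3S,4R)-2-ethenyl-5,7-dimethoxy-2-methyl-4-phenyl-3-[2-(phenylsulfonyl)ethyl]chroman | C=C[C@]1(C)[C@@H](CCS(=O)(=O)c2ccccc2)[C@H](c2ccccc2)c2c(OC)cc(OC)cc2O1 | intermediate
12 | 4,4-dimethylcyclopent-2-en-1-one | O=C1C=CC(C)(C)C1 | starting material
13 | potassium trifluoro(vinyl)borate | C=C[B-](F)(F)F.[K+] | starting material
14 | (3S)-3-ethenyl-4,4-dimethylcyclopentan-1-one | C=C[C@@H]1CC(=O)CC1(C)C | intermediate
15 | 2-(trifluoroacetyl) derivative of 14 (enolisable 1,3-diketone, vinyl-bearing carbon unchanged) | C=C[C@@H]1C(C(=O)C(F)(F)F)C(=O)CC1(C)C | intermediate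
16 | (3S)-2-diazo-3-ethenyl-4,4-dimethylcyclopentan-1-one | C=C[C@@H]1C(=[N+]=[N-])C(=O)CC1(C)C | intermediate
17 | (2-ethenyl-3,3-dimethylcyclobutylidene)methanone (ketene, vinyl-bearing carbon as in 16) | C=C[C@@H]1C(=C=O)CC1(C)C | intermediate
18 | methyl (1R,2R)-2-ethenyl-3,3-dimethylcyclobutane-1-carboxylate (cis) | C=C[C@@H]1[C@H](C(=O)OC)CC1(C)C | intermediate
19 | methyl (1S,2R)-2-ethenyl-3,3-dimethylcyclobutane-1-carboxylate (trans) | C=C[C@@H]1[C@@H](C(=O)OC)CC1(C)C | intermediate
20 | 1-[(1S,2R)-2-ethenyl-3,3-dimethylcyclobutyl]-3-[(2R,3S,4R)-2-ethenyl-5,7-dimethoxy-2-methyl-4-phenylchroman-3-yl]-2-(phenylsulfonyl)propan-1-one | C=C[C@@H]1[C@@H](C(=O)C(S(=O)(=O)c2ccccc2)C[C@H]2[C@H](c3ccccc3)c3c(OC)cc(OC)cc3O[C@]2(C)C=C)CC1(C)C | intermediate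
21 | 1-[(1S,2R)-2-ethenyl-3,3-dimethylcyclobutyl]-3-[(2R,3S,4R)-2-ethenyl-5,7-dimethoxy-2-methyl-4-phenylchroman-3-yl]propan-1-one | C=C[C@@H]1[C@@H](C(=O)CC[C@H]2[C@H](c3ccccc3)c3c(OC)cc(OC)cc3O[C@]2(C)C=C)CC1(C)C | intermediate
22 | chroman- and cyclobutane-fused (Z)-cyclononenone, 5,7-dimethoxy | O=C1CC[C@H]2[C@H](c3ccccc3)c3c(OC)cc(OC)cc3O[C@]2(C)/C=C\[C@@H]2[C@@H]1CC2(C)C | intermediate
23 | chroman- and cyclobutane-fused cyclononanone, 5,7-dimethoxy | O=C1CC[C@H]2[C@H](c3ccccc3)c3c(OC)cc(OC)cc3O[C@]2(C)CC[C@@H]2[C@@H]1CC2(C)C | intermediate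
24 | methylidene compound (target skeleton, 5,7-dimethoxy, ring A positions 6 and 8 unsubstituted) | C=C1CC[C@H]2[C@H](c3ccccc3)c3c(OC)cc(OC)cc3O[C@]2(C)CC[C@@H]2[C@@H]1CC2(C)C | intermediate
25 | 6,8-dibromo derivative of 24 | C=C1CC[C@H]2[C@H](c3ccccc3)c3c(OC)c(Br)c(OC)c(Br)c3O[C@]2(C)CC[C@@H]2[C@@H]1CC2(C)C | intermediate
26 | 6,8-diformyl derivative of 24 (target 5,7-di-O-methyl ether) | C=C1CC[C@H]2[C@H](c3ccccc3)c3c(OC)c(C=O)c(OC)c(C=O)c3O[C@]2(C)CC[C@@H]2[C@@H]1CC2(C)C | intermediate
27 | CNP0253700.4 (6,8-diformyl-5,7-dihydroxy chroman fused to the methylidene-bearing cyclononane and the gem-dimethylcyclobutane) | C=C1CC[C@H]2[C@H](c3ccccc3)c3c(O)c(C=O)c(O)c(C=O)c3O[C@]2(C)CC[C@@H]2[C@@H]1CC2(C)C | target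

Total steps: 16. Longest linear sequence: 13 steps (1–5, then 9–16); the cyclobutane branch (steps 6–8) joins at step 9.

Steps most likely to fail

Step 11. Neither vinyl group forms the ruthenium alkylidene quickly, since one sits on a quaternary ether carbon and the other beside the gem-dimethyl carbon, so intermolecular metathesis or catalyst decay may overtake the nine-membered ring closure. The fallback is a relay ring-closing metathesis that sets out from 7 and comes back at 22. Ketal 7 is substituted under the conditions of step 4 with potassium trifluoro[3-(prop-2-en-1-yloxy)prop-1-yn-1-yl]borate F1 (from allyl propargyl ether with n-BuLi, B(OMe)3 and KHF2) to give the 2-[3-(allyloxy)prop-1-ynyl]chroman sulfone F2, which has C2 configured as in 10. Semihydrogenation over Pd/CaCO3–Pb(OAc)2 gives the (Z)-allyl ether diene F3. Acylation of its sulfone dianion with 19 as in step 9 gives the β-keto sulfone F4, and SmI2 as in step 10 gives the relay triene ketone F5. With RuCl2(=CHPh)(PCy3)(H2IMes) in dilute toluene the catalyst should load on the unhindered allyl ether terminus and extrude 2,5-dihydrofuran, which places it on the carbon attached to chroman C2. From there it closes the nine-membered ring onto the cyclobutyl vinyl group and gives 22.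

Step 4. The oxocarbenium ion may be captured on the face syn to the C3 arm, because the pseudo-axial 4-phenyl group shields the other face, which would give the C2 epimer; loss of the C3 proton from the ion may also erode the 3,4-trans relationship. The fallback reverses the order in which the two C2 substituents arrive; it sets out from 5 and comes back at 9. LiC≡CSiMe3 activated by BF3·OEt2 (THF, −78 °C, where addition should outrun enolisation) adds once to lactone 5 to give the 2-[(trimethylsilyl)ethynyl]chroman-2-ol hemiketal F6. AlMe3 (CH2Cl2, −78 → 0 °C) then delivers methyl to the alkynyl-stabilised oxocarbenium ion. The same facial bias now puts methyl where the alkyne went before, giving 9, which is desilylated to 10 as in step 4.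

Step 6. Insertion of the enone into the vinyl–rhodium bond at the carbon beside the quaternary centre may be slow, so that hydrolysis of the vinylboron reagent takes over and conversion stays low. The fallback is a copper-catalysed conjugate addition of a more reactive vinylaluminium surrogate; it sets out from 12 and comes back at 14. The reagent i-Bu2Al[C(SiMe3)=CH2] (from trimethylsilylacetylene and i-Bu2AlH), with Cu(OTf)2 and a chiral N-heterocyclic carbene ligand, should give (R)-4,4-dimethyl-3-[1-(trimethylsilyl)ethenyl]cyclopentan-1-one F7, which has the same spatial arrangement as 14. Protodesilylation with CF3CO2H then gives 14.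

Further compounds
F1 | step 11 | potassium trifluoro[3-(prop-2-en-1-yloxy)prop-1-yn-1-yl]borate | C=CCOCC#C[B-](F)(F)F.[K+]
F2 | step 11 | (3S,4R)-5,7-dimethoxy-2-methyl-4-phenyl-3-[2-(phenylsulfonyl)ethyl]-2-[3-(prop-2-en-1-yloxy)prop-1-yn-1-yl]chroman, C2 as in 10 | C=CCOCC#C[C@]1(C)[C@@H](CCS(=O)(=O)c2ccccc2)[C@H](c2ccccc2)c2c(OC)cc(OC)cc2O1
F3 | step 11 | (3S,4R)-5,7-dimethoxy-2-methyl-4-phenyl-3-[2-(phenylsulfonyl)ethyl]-2-[(1Z)-3-(prop-2-en-1-yloxy)prop-1-en-1-yl]chroman, C2 as in 11 | C=CCOC/C=C\[C@]1(C)[C@@H](CCS(=O)(=O)c2ccccc2)[C@H](c2ccccc2)c2c(OC)cc(OC)cc2O1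
F4 | step 11 | β-keto sulfone analogue of 20 with the (1Z)-3-(prop-2-en-1-yloxy)prop-1-en-1-yl group in place of the chroman vinyl group | C=C[C@@H]1[C@@H](C(=O)C(S(=O)(=O)c2ccccc2)C[C@H]2[C@H](c3ccccc3)c3c(OC)cc(OC)cc3O[C@]2(C)/C=C\COCC=C)CC1(C)C
F5 | step 11 | relay triene ketone, analogue of 21 with the (1Z)-3-(prop-2-en-1-yloxy)prop-1-en-1-yl group in place of the chroman vinyl group | C=C[C@@H]1[C@@H](C(=O)CC[C@H]2[C@H](c3ccccc3)c3c(OC)cc(OC)cc3O[C@]2(C)/C=C\COCC=C)CC1(C)C
F6 | step 4 | (3S,4R)-5,7-dimethoxy-4-phenyl-3-[2-(phenylsulfonyl)ethyl]-2-[(trimethylsilyl)ethynyl]chroman-2-ol (hemiketal, both C2 epimers) | C[Si](C)(C)C#CC1(O)[C@@H](CCS(=O)(=O)c2ccccc2)[C@H](c2ccccc2)c2c(OC)cc(OC)cc2O1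
F7 | step 6 | (R)-4,4-dimethyl-3-[1-(trimethylsilyl)ethenyl]cyclopentan-1-one | C=C([Si](C)(C)C)[C@@H]1CC(=O)CC1(C)C
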